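Assumption: the SMILES is read, in labdane numbering, as (12E)-7β-acetoxylabda-12,14-diene-6β,8α-diol of the normal series (5α-H, 9α-H, 8β-Me, 10β-Me); α/β labels below use this numbering.

**Retrosynthetic overview**
1. C7–OAc is made last, by site-selective acetylation of the 6β,7β,8α-triol (only the equatorial secondary OH reacts).
2. C14=C15 and C12=C13 come from two Wittig olefinations of a C12 lactol, itself obtained from the γ-lactone with DIBAL-H.
3. C6–O and C7–O (key bonds) come from a double, retentive C–H hydroxylation on the β-face of ring B of (+)-sclareolide.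
4. No ring is built: the trans-decalin with C5, C8, C9 and C10 (8α-O, 8β-Me) is bought as (+)-sclareolide, and its lactone ring is opened to become the side chain.

**Route**

Step 1
Reactants: 1 (+)-sclareolide (13,14,15,16-tetranorlabdan-12,8α-olide)
Product: 3 sclareolide-6β,7β-diol, via sclareolide-7β-ol 2 (not isolated)
Conditions: engineered P450 monooxygenase (ring-B variant derived from the forskolin-pathway CYP76AH 6β,7β-hydroxylase, with its reductase, yeast microsomes), NADP+ (cat.), glucose, glucose dehydrogenase, air, KPi pH 7.5, 5% DMSO, 28 °C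
Reagents that add atoms: dioxygen, O=O
Why: Proposed new method: a P450 pocket re-shaped for the smaller γ-lactone holds 1 with the β-face of ring B over the heme, so that Compound I (FeIV=O porphyrin radical cation) abstracts the only two secondary hydrogens this face offers besides three methyl groups, first the exposed equatorial 7β-H and then the axial 6β-H (whose removal relieves the strain of three syn-axial methyls), and hydroxyl rebound on the same face replaces each H with retention, which forms both key C–O bonds and sets C7 (β-OH) and C6 (β-OH); any over-oxidation to a 6- or 7-ketone is corrected in step 2, where hydride enters from the open α-face; the closest known reactions are the P450 hydrogen-abstraction/oxygen-rebound hydroxylation of sclareolide at C3 by P450-BM3 variants and the 6β,7β-hydroxylation of the manoyl oxide core in forskolin biosynthesis, neither shown for ring B of sclareolide.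

Step 2
Reactants: 3 sclareolide-6β,7β-diol
Product: 4 lactol 8α,12-epoxy-13,14,15,16-tetranorlabdane-6β,7β,12-triol (C12 anomers)
Conditions: DIBAL-H (4 equiv), CH2Cl2/THF, −78 °C; Rochelle salt
Reagents that add atoms: none
Why: DIBAL-H lactone-to-lactol reduction, in which the tetrahedral aluminium hemiacetal survives at −78 °C and gives the lactol on work-up (two equivalents are consumed by the diol); no ring stereocentre is touched and the C12 anomers are inconsequential.

Step 3
Reactants: 4 lactol 8α,12-epoxy-13,14,15,16-tetranorlabdane-6β,7β,12-triol; 5 2-(triphenylphosphoranylidene)propanal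
Product: 6 (12E)-6β,7β,8α-trihydroxy-15-norlabd-12-en-14-al
Conditions: 5 (2.5 equiv), PhCO2H (10 mol %), toluene, 100 °C
Reagents that add atoms: 2-(triphenylphosphoranylidene)propanal, CC(C=O)=P(c1ccccc1)(c1ccccc1)c1ccccc1
Why: Wittig olefination of the hydroxy-aldehyde tautomer of the lactol with a stabilised α-methyl ylide, whose reversible oxaphosphetane formation gives the (E)-trisubstituted enal (C12=C13) and frees the 8α-OH.

Step 4
Reactants: 6 (12E)-6β,7β,8α-trihydroxy-15-norlabd-12-en-14-al; 7 methyltriphenylphosphonium bromide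
Product: 9 (12E)-labda-12,14-diene-6β,7β,8α-triol, via methylenetriphenylphosphorane 8 (not isolated)
Conditions: 7 (6 equiv), KOtBu (5.5 equiv), THF, 0 °C; then 6, 0 °C to rt
Reagents that add atoms: methyltriphenylphosphonium bromide, C[P+](c1ccccc1)(c1ccccc1)c1ccccc1.[Br-]
Why: Wittig methylenation is 1,2-selective for the aldehyde, leaves the (E)-C12=C13 bond untouched and, with excess ylide, tolerates the three hydroxyls as alkoxides.

Step 5
Reactants: 9 (12E)-labda-12,14-diene-6β,7β,8α-triol; 10 acetic anhydride
Product: 11 (12E)-7β-acetoxylabda-12,14-diene-6β,8α-diol (CNP0225877.1)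
Conditions: Ac2O (1.2 equiv), pyridine, 0 °C
Reagents that add atoms: acetic anhydride, CC(=O)OC(C)=O
Why: Site-selective O-acylation, since only the equatorial secondary 7β-OH is reactive (6β-OH is axial between the syn-axial 4β-, 8β- and 10β-methyls and 8α-OH is tertiary), the same selectivity as in the 7-O-acetylation of 7-deacetylforskolin.

**Compound list**
1 | (+)-sclareolide (13,14,15,16-tetranorlabdan-12,8α-olide; 5α-H, 9α-H, 8β-Me, 10β-Me) | O=C1C[C@H]2[C@](C)(O1)CC[C@H]3C(C)(C)CCC[C@@]32C | starting material
2 | sclareolide-7β-ol (7β-hydroxysclareolide, equatorial OH) | O=C1C[C@H]2[C@](C)(O1)[C@@H](O)C[C@H]3C(C)(C)CCC[C@@]32C | intermediate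
3 | sclareolide-6β,7β-diol (6β-OH axial, 7β-OH equatorial, both cis to the 10-methyl) | O=C1C[C@H]2[C@](C)(O1)[C@@H](O)[C@@H](O)[C@H]3C(C)(C)CCC[C@@]32C | intermediate
4 | lactol 8α,12-epoxy-13,14,15,16-tetranorlabdane-6β,7β,12-triol (mixture of C12 anomers) | OC1C[C@H]2[C@](C)(O1)[C@@H](O)[C@@H](O)[C@H]3C(C)(C)CCC[C@@]32C | intermediate
5 | 2-(triphenylphosphoranylidene)propanal | CC(C=O)=P(c1ccccc1)(c1ccccc1)c1ccccc1 | starting material
6 | (12E)-6β,7β,8α-trihydroxy-15-norlabd-12-en-14-al | O=C/C(C)=C/C[C@H]1[C@](C)(O)[C@@H](O)[C@@H](O)[C@H]2C(C)(C)CCC[C@@]21C | intermediate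
7 | methyltriphenylphosphonium bromide | C[P+](c1ccccc1)(c1ccccc1)c1ccccc1.[Br-] | starting material
8 | methylenetriphenylphosphorane | C=P(c1ccccc1)(c1ccccc1)c1ccccc1 | intermediate
9 | (12E)-labda-12,14-diene-6β,7β,8α-triol | C=C/C(C)=C/C[C@H]1[C@](C)(O)[C@@H](O)[C@@H](O)[C@H]2C(C)(C)CCC[C@@]21C | intermediate
10 | acetic anhydride | CC(=O)OC(C)=O | starting material
11 | (12E)-7β-acetoxylabda-12,14-diene-6β,8α-diol (CNP0225877.1) | C=C/C(C)=C/C[C@H]1[C@](C)(O)[C@@H](OC(C)=O)[C@@H](O)[C@H]2C(C)(C)CCC[C@@]21C | target

**Step count and risks**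

Total steps: 5. Longest linear sequence: 5 steps (1 to 11).

The three steps most likely to fail:

Step 1 (the proposed new step). The enzyme does not yet exist. It may prefer ring A (C1–C3), or stop at the mono-ol 2. The fallback uses known chemistry, sets out from 1 and comes back at 3. Lactone 1 is opened and esterified with H2SO4 in refluxing MeOH (E1 loss of the C8 carboxylate). The Δ7 isomer, methyl 13,14,15,16-tetranorlabd-7-en-12-oate F1, is separated from its Δ8(17) and Δ8 isomers on AgNO3–silica. Allylic oxidation with CrO3·3,5-dimethylpyrazole gives methyl 6-oxo-13,14,15,16-tetranorlabd-7-en-12-oate F2. Luche reduction (NaBH4, CeCl3, MeOH, hydride from the α-face) gives methyl 6β-hydroxy-13,14,15,16-tetranorlabd-7-en-12-oate F3. VO(acac)2/t-BuOOH then delivers oxygen syn to the 6β-OH to give methyl 7β,8β-epoxy-6β-hydroxy-13,14,15,16-tetranorlabdan-12-oate F4. Without isolation, CSA makes the ester carbonyl attack C8 anti to the epoxide oxygen, which closes the 8α-lactone, releases the 7β-OH and gives 3.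

Step 3. The hindered lactol opens slowly, the formyl ylide is sluggish, and the freed 8α-OH can add back to the enal (oxa-Michael to the 8α,12-ether). The fallback sets out from 4 and comes back at 6 by way of the ester oxidation level. The more nucleophilic ethyl 2-(triphenylphosphoranylidene)propanoate (toluene, 80 °C) gives the less electrophilic ethyl (12E)-6β,7β,8α-trihydroxy-15-norlabd-12-en-14-oate F5. DIBAL-H reduces it to (12E)-15-norlabd-12-ene-6β,7β,8α,14-tetraol F6, and MnO2 oxidises only the primary allylic alcohol to enal 6.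

Step 4. The strongly basic ylide meets three free hydroxyls and a γ-hydroxy enal (alkoxide oxa-Michael, incomplete conversion). The fallback sets out from 6 and comes back at 9 by a Peterson olefination instead of a Wittig reaction. Excess Me3SiCH2MgCl/CeCl3 adds 1,2 to the aldehyde to give (12E)-15-(trimethylsilyl)labd-12-ene-6β,7β,8α,14-tetraol F7 (C14 epimers), and KH-induced syn-elimination of silanolate gives 9.

Further compounds
F1 | step 1 | methyl 13,14,15,16-tetranorlabd-7-en-12-oate | COC(=O)C[C@H]1C(C)=CC[C@H]2C(C)(C)CCC[C@@]21C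
F2 | step 1 | methyl 6-oxo-13,14,15,16-tetranorlabd-7-en-12-oate | COC(=O)C[C@H]1C(C)=CC(=O)[C@H]2C(C)(C)CCC[C@@]21C
F3 | step 1 | methyl 6β-hydroxy-13,14,15,16-tetranorlabd-7-en-12-oate | COC(=O)C[C@H]1C(C)=C[C@@H](O)[C@H]2C(C)(C)CCC[C@@]21C
F4 | step 1 | methyl 7β,8β-epoxy-6β-hydroxy-13,14,15,16-tetranorlabdan-12-oate | COC(=O)C[C@H]1[C@@]3(C)O[C@H]3[C@@H](O)[C@H]2C(C)(C)CCC[C@@]21C
F5 | step 3 | ethyl (12E)-6β,7β,8α-trihydroxy-15-norlabd-12-en-14-oate | CCOC(=O)/C(C)=C/C[C@H]1[C@](C)(O)[C@@H](O)[C@@H](O)[C@H]2C(C)(C)CCC[C@@]21C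
F6 | step 3 | (12E)-15-norlabd-12-ene-6β,7β,8α,14-tetraol | OC/C(C)=C/C[C@H]1[C@](C)(O)[C@@H](O)[C@@H](O)[C@H]2C(C)(C)CCC[C@@]21C
F7 | step 4 | (12E)-15-(trimethylsilyl)labd-12-ene-6β,7β,8α,14-tetraol (C14 epimers) | C[Si](C)(C)CC(O)/C(C)=C/C[C@H]1[C@](C)(O)[C@@H](O)[C@@H](O)[C@H]2C(C)(C)CCC[C@@]21C
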